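**Strategy.** The tetrahydrofuran is disconnected at the O1–C2 bond, where C2 is the benzylic ring carbon whose aryl group is trans to the C3 hydroxymethyl. The feature exploited is that C2 sits para to the free phenolic OH of its 4-hydroxy-3,5-dimethoxyphenyl ring. DDQ converts this p-hydroxybenzyl CH2 into a p-quinone methide, and the C5 hydroxyl closes the ring by 1,6-addition, creating the O1–C2 bond and the C2 stereocentre in one C–H functionalising operation. The precursor is an open-chain 1,4-diarylbutan-1-ol that already carries C3, C4 and C5, assembled in one pot by conjugate addition–aldol reaction on (5R)-5-menthyloxy-2(5H)-furanone; its second aryl ring is silyl-capped.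

Key step: step 7

Remark: C2–C5 and O1 denote throughout the atoms that end up in the tetrahydrofuran ring (C2 aryl trans to the C3 CH2OH, 2S; C5 aryl cis to the C4 CH2OH, 5R); C9 and C9' are the CH2O carbons on C3 and C4.
Remark: compounds 1, 3 and 5 are taken as commercially available.

Step 1
Reactants: 1 syringaldehyde (4-hydroxy-3,5-dimethoxybenzaldehyde)
Product: 2 3,5-dimethoxy-4-(triisopropylsilyloxy)benzaldehyde
Conditions: TIPSCl, imidazole, DMF, rt
Reagents that add atoms: triisopropylsilyl chloride, CC(C)[Si](Cl)(C(C)C)C(C)C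
Why: O-silylation of the phenol caps the ring that must not form a quinone methide later, the bulky TIPS ether being expected to survive organolithium, LiAlH4 and Raney Ni conditions.

Step 2
Reactants: 3 4-(benzyloxy)-3,5-dimethoxybenzaldehyde
Product: 4 2-[4-(benzyloxy)-3,5-dimethoxyphenyl]-1,3-dithiane
Conditions: HS(CH2)3SH, BF3·OEt2 (cat.), CH2Cl2, 0 °C to rt
Reagents that add atoms: propane-1,3-dithiol, SCCCS
Why: Lewis-acid-catalysed dithioacetalization turns the aldehyde carbon (future C2) into an acyl-anion equivalent (umpolung).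

Step 3
Reactants: 4 2-[4-(benzyloxy)-3,5-dimethoxyphenyl]-1,3-dithiane; 5 (5R)-5-[(1R,2S,5R)-menthyloxy]furan-2(5H)-one; 2 3,5-dimethoxy-4-(triisopropylsilyloxy)benzaldehyde
Product: 8 (3S,4R,5R)-4-{2-[4-(benzyloxy)-3,5-dimethoxyphenyl]-1,3-dithian-2-yl}-3-{(R)-[3,5-dimethoxy-4-(triisopropylsilyloxy)phenyl](hydroxy)methyl}-5-[(1R,2S,5R)-menthyloxy]dihydrofuran-2(3H)-one, via lithiated dithiane 6 (not isolated), via lithium enolate 7 (not isolated)
Conditions: n-BuLi, THF, −78 to −20 °C; 5, −78 °C; 2, −78 °C; aq. NH4Cl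
Reagents that add atoms: none
Why: Tandem conjugate addition–aldol reaction in which the lithiated aryldithiane adds 1,4 to the butenolide anti to the acetal menthyloxy group (sets C3), and the ring-locked E-enolate 7 then adds to aldehyde 2 anti to the dithianyl group through a chair Zimmerman–Traxler transition state with the aryl group equatorial, which sets C4 (trans to C3) and should favour the anti-aldol (R)-carbinol at C5, any carbinol epimer being removed by chromatography.

Step 4
Reactants: 8 the lactone adduct from step 3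
Product: 9 (1R,2R,3R)-3-{2-[4-(benzyloxy)-3,5-dimethoxyphenyl]-1,3-dithian-2-yl}-1-[3,5-dimethoxy-4-(triisopropylsilyloxy)phenyl]-2-(hydroxymethyl)butane-1,4-diol
Conditions: LiAlH4, THF, 0 °C to rt
Reagents that add atoms: none
Why: Hydride reduction of the lactone carbonyl, followed by collapse of the released menthyl hemiacetal to an aldehyde and its reduction, unveils both hydroxymethyl groups (C9 and C9') and expels menthol without touching C3, C4 or C5.

Step 5
Reactants: 9 the triol from step 4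
Product: 10 (1R,2R,3R)-3-{2-[4-(benzyloxy)-3,5-dimethoxyphenyl]-1,3-dithian-2-yl}-4-(tert-butyldimethylsilyloxy)-2-[(tert-butyldimethylsilyloxy)methyl]-1-[3,5-dimethoxy-4-(triisopropylsilyloxy)phenyl]butan-1-ol
Conditions: TBSCl (2.2 equiv), imidazole, DMF, 0 °C
Reagents that add atoms: tert-butyldimethylsilyl chloride, CC(C)(C)[Si](C)(C)Cl
Why: Sterically controlled silylation caps the two primary hydroxyls and leaves the hindered secondary benzylic C5–OH free, so that later only this oxygen can reach C2.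

Step 6
Reactants: 10 the bis-TBS ether from step 5
Product: 11 (1R,2R,3R)-2,3-bis[(tert-butyldimethylsilyloxy)methyl]-4-(4-hydroxy-3,5-dimethoxyphenyl)-1-[3,5-dimethoxy-4-(triisopropylsilyloxy)phenyl]butan-1-ol
Conditions: Raney Ni (W-2, excess), H2 (1 atm), EtOH, rt to 50 °C
Reagents that add atoms: none
Why: Raney Ni hydrogenolysis cleaves both C–S bonds of the dithioketal (C2 becomes CH2) and the aryl benzyl ether in one operation, which should give the free phenol while the silyl ethers and the benzylic alcohol persist under neutral conditions.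

Step 7
Reactants: 11 the phenolic butan-1-ol from step 6
Product: 13 4-{(2S,3R,4R,5R)-3,4-bis[(tert-butyldimethylsilyloxy)methyl]-5-[3,5-dimethoxy-4-(triisopropylsilyloxy)phenyl]tetrahydrofuran-2-yl}-2,6-dimethoxyphenol, via p-quinone methide 12 (not isolated)
Conditions: DDQ (1.05 equiv), CH2Cl2, 0 °C; aq. NaHCO3
Reagents that add atoms: none
Why: DDQ removes two electrons and two protons (the phenolic O–H and one benzylic C2–H) from the free 4-hydroxy-3,5-dimethoxybenzyl group, giving p-quinone methide 12 whose exocyclic carbon C2 is a strong 1,6-acceptor, and the C5 hydroxyl adds to it with rearomatization; the closest known reaction type is the DDQ-mediated oxidative cycloetherification of 4-(hydroxyalkyl)phenols through p-quinone methides, the laboratory counterpart of quinone methide trapping in lignan biosynthesis. The tetrahydrofuran ring (O1, C2, C3, C4, C5) closes in a 5-exo-trig mode, the attacked C2=C(aryl) double bond lying outside the new ring. The new C2 stereocentre is controlled by the adjacent C3 centre: in the envelope transition state the quinonoid ring avoids the C3 CH2OTBS group (allylic strain), which places the aryl group trans to it, and because the free phenol allows the C2–O1 bond alone to reopen to 12, any 2,3-cis isomer should drain into the more stable 2,3-trans product. C3, C4 and C5 are not touched, since the C5–O1 bond belongs to the silyl-capped ring, which cannot form a quinone methide. The step needs site selectivity (only the free-phenol ring is oxidized, secured by the TIPS cap on the other ring), O-regioselectivity (only the C5 oxygen can reach C2 because both primary hydroxyls are TBS ethers) and O- over C-attack (the capped aryl ring could close an aryltetralin), which low temperature, one equivalent of oxidant and an immediate basic quench should secure.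

Step 8
Reactants: 13 the silylated tetrahydrofuran from step 7
Product: 14 [(2S,3R,4R,5R)-2,5-bis(4-hydroxy-3,5-dimethoxyphenyl)tetrahydrofuran-3,4-diyl]dimethanol
Conditions: Bu4NF (4 equiv), AcOH (4 equiv), THF, 0 °C to rt
Reagents that add atoms: none
Why: Fluoride-mediated desilylation cleaves the two primary TBS ethers and the aryl TIPS ether, the acetic acid buffer keeping the phenols protonated so that neither benzylic ether centre should open or epimerize.

**Compound list**

1 | syringaldehyde (4-hydroxy-3,5-dimethoxybenzaldehyde) | COc1cc(C=O)cc(OC)c1O | starting material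
2 | 3,5-dimethoxy-4-(triisopropylsilyloxy)benzaldehyde | COc1cc(C=O)cc(OC)c1O[Si](C(C)C)(C(C)C)C(C)C | intermediate
3 | 4-(benzyloxy)-3,5-dimethoxybenzaldehyde | COc1cc(C=O)cc(OC)c1OCc1ccccc1 | starting material
4 | 2-[4-(benzyloxy)-3,5-dimethoxyphenyl]-1,3-dithiane | COc1cc(C2SCCCS2)cc(OC)c1OCc1ccccc1 | intermediate
5 | (5R)-5-[(1R,2S,5R)-menthyloxy]furan-2(5H)-one | O=C1C=C[C@H](O[C@@H]2C[C@H](C)CC[C@H]2C(C)C)O1 | starting material
6 | 2-lithio-2-[4-(benzyloxy)-3,5-dimethoxyphenyl]-1,3-dithiane | [Li]C1(c2cc(OC)c(OCc3ccccc3)c(OC)c2)SCCCS1 | intermediate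
7 | lithium enolate of (4R,5R)-4-{2-[4-(benzyloxy)-3,5-dimethoxyphenyl]-1,3-dithian-2-yl}-5-[(1R,2S,5R)-menthyloxy]dihydrofuran-2(3H)-one | [Li]OC1=C[C@@H](C2(c3cc(OC)c(OCc4ccccc4)c(OC)c3)SCCCS2)[C@H](O[C@@H]2C[C@H](C)CC[C@H]2C(C)C)O1 | intermediate
8 | (3S,4R,5R)-4-{2-[4-(benzyloxy)-3,5-dimethoxyphenyl]-1,3-dithian-2-yl}-3-{(R)-[3,5-dimethoxy-4-(triisopropylsilyloxy)phenyl](hydroxy)methyl}-5-[(1R,2S,5R)-menthyloxy]dihydrofuran-2(3H)-one | O=C1O[C@@H](O[C@@H]2C[C@H](C)CC[C@H]2C(C)C)[C@H](C2(c3cc(OC)c(OCc4ccccc4)c(OC)c3)SCCCS2)[C@H]1[C@@H](O)c1cc(OC)c(O[Si](C(C)C)(C(C)C)C(C)C)c(OC)c1 | intermediate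
9 | (1R,2R,3R)-3-{2-[4-(benzyloxy)-3,5-dimethoxyphenyl]-1,3-dithian-2-yl}-1-[3,5-dimethoxy-4-(triisopropylsilyloxy)phenyl]-2-(hydroxymethyl)butane-1,4-diol | O[C@@H](c1cc(OC)c(O[Si](C(C)C)(C(C)C)C(C)C)c(OC)c1)[C@@H](CO)[C@@H](C1(c2cc(OC)c(OCc3ccccc3)c(OC)c2)SCCCS1)CO | intermediate
10 | (1R,2R,3R)-3-{2-[4-(benzyloxy)-3,5-dimethoxyphenyl]-1,3-dithian-2-yl}-4-(tert-butyldimethylsilyloxy)-2-[(tert-butyldimethylsilyloxy)methyl]-1-[3,5-dimethoxy-4-(triisopropylsilyloxy)phenyl]butan-1-ol | O[C@@H](c1cc(OC)c(O[Si](C(C)C)(C(C)C)C(C)C)c(OC)c1)[C@@H](CO[Si](C)(C)C(C)(C)C)[C@@H](C1(c2cc(OC)c(OCc3ccccc3)c(OC)c2)SCCCS1)CO[Si](C)(C)C(C)(C)C | intermediate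
11 | (1R,2R,3R)-2,3-bis[(tert-butyldimethylsilyloxy)methyl]-4-(4-hydroxy-3,5-dimethoxyphenyl)-1-[3,5-dimethoxy-4-(triisopropylsilyloxy)phenyl]butan-1-ol | O[C@@H](c1cc(OC)c(O[Si](C(C)C)(C(C)C)C(C)C)c(OC)c1)[C@@H](CO[Si](C)(C)C(C)(C)C)[C@@H](Cc1cc(OC)c(O)c(OC)c1)CO[Si](C)(C)C(C)(C)C | intermediate
12 | 4-{(2R,3R,4R)-2,3-bis[(tert-butyldimethylsilyloxy)methyl]-4-hydroxy-4-[3,5-dimethoxy-4-(triisopropylsilyloxy)phenyl]butylidene}-2,6-dimethoxycyclohexa-2,5-dien-1-one | O[C@@H](c1cc(OC)c(O[Si](C(C)C)(C(C)C)C(C)C)c(OC)c1)[C@@H](CO[Si](C)(C)C(C)(C)C)[C@@H](C=C1C=C(OC)C(=O)C(OC)=C1)CO[Si](C)(C)C(C)(C)C | intermediate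
13 | 4-{(2S,3R,4R,5R)-3,4-bis[(tert-butyldimethylsilyloxy)methyl]-5-[3,5-dimethoxy-4-(triisopropylsilyloxy)phenyl]tetrahydrofuran-2-yl}-2,6-dimethoxyphenol | COc1cc([C@H]2O[C@@H](c3cc(OC)c(O[Si](C(C)C)(C(C)C)C(C)C)c(OC)c3)[C@@H](CO[Si](C)(C)C(C)(C)C)[C@@H]2CO[Si](C)(C)C(C)(C)C)cc(OC)c1O | intermediate
14 | [(2S,3R,4R,5R)-2,5-bis(4-hydroxy-3,5-dimethoxyphenyl)tetrahydrofuran-3,4-diyl]dimethanol | COc1cc([C@H]2O[C@@H](c3cc(OC)c(O)c(OC)c3)[C@@H](CO)[C@@H]2CO)cc(OC)c1O | target

**Step count.** Total: 8 steps. Longest linear sequence: 7 steps (steps 2 to 8 from 3, or steps 1 and 3 to 8 from 1).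

**Steps most likely to fail**

1. Step 7. The reduced quinone is acidic and DDQ is a strong oxidant, so the phenolic product may be oxidized further at its benzylic ether carbon, or the quinone methide may be attacked by carbon of the silyl-capped aryl ring instead of by oxygen. The fallback leaves the route at 8 and rejoins it at 13, generating the same quinone methide without any oxidant. The dithiane of 8 is hydrolysed with HgO and BF3·OEt2 in aqueous THF to the aryl ketone lactone F1. LiAlH4 in THF then reduces ketone, lactone and acetal carbon to the tetraol F2, formed as both C2 epimers, which converge later. TBSCl and imidazole cap the two primary hydroxyls to give the bis-silyl ether diol F3. Hydrogenolysis (H2, Pd/C, EtOAc, trace Et3N) removes the benzyl ether to give the p-hydroxybenzylic alcohol F4. Pyridinium p-toluenesulfonate in CH2Cl2 at 0 °C should then dehydrate F4 to quinone methide 12, which closes to 13 under the same stereocontrol.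

2. Step 3. Facial selectivity at the aldehyde carbon may be poor (boat instead of chair transition state, or equilibration of the aldolate), giving a mixture of C5 carbinol epimers. The fallback sets out from 8 obtained as such a mixture and returns to 8 as a single epimer, replacing substrate control by reagent control. MnO2 in CH2Cl2 oxidizes both epimers to the one β-keto lactone F5. Reduction with BH3·SMe2 under catalysis by (S)-2-methyl-CBS-oxazaborolidine in THF at −20 °C should then deliver hydride to the face that gives the (R)-carbinol, with the aryl group acting as the large substituent.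

3. Step 6. On Raney Ni the benzyl ether may be cleaved incompletely, or the benzylic C5–O bond may be hydrogenolysed during the longer exposure needed. The fallback sets out from 10 and returns at 11, separating the two events by mechanism. Homolytic desulfurization with Bu3SnH and AIBN in toluene at reflux should give the benzyl ether F6 with the benzylic alcohol untouched. A short hydrogenolysis over Pd/C (H2, EtOAc, rt) then frees the phenol to give 11.

**Further compounds**

F1 | step 7 | (3S,4R,5R)-4-[4-(benzyloxy)-3,5-dimethoxybenzoyl]-3-{(R)-[3,5-dimethoxy-4-(triisopropylsilyloxy)phenyl](hydroxy)methyl}-5-[(1R,2S,5R)-menthyloxy]dihydrofuran-2(3H)-one | O=C1O[C@@H](O[C@@H]2C[C@H](C)CC[C@H]2C(C)C)[C@H](C(=O)c2cc(OC)c(OCc3ccccc3)c(OC)c2)[C@H]1[C@@H](O)c1cc(OC)c(O[Si](C(C)C)(C(C)C)C(C)C)c(OC)c1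
F2 | step 7 | (1R,2R,3R)-4-[4-(benzyloxy)-3,5-dimethoxyphenyl]-1-[3,5-dimethoxy-4-(triisopropylsilyloxy)phenyl]-2,3-bis(hydroxymethyl)butane-1,4-diol, mixture of C-4 epimers | O[C@@H](c1cc(OC)c(O[Si](C(C)C)(C(C)C)C(C)C)c(OC)c1)[C@@H](CO)[C@@H](C(O)c1cc(OC)c(OCc2ccccc2)c(OC)c1)CO
F3 | step 7 | (1R,2R,3R)-4-[4-(benzyloxy)-3,5-dimethoxyphenyl]-2,3-bis[(tert-butyldimethylsilyloxy)methyl]-1-[3,5-dimethoxy-4-(triisopropylsilyloxy)phenyl]butane-1,4-diol, mixture of C-4 epimers | O[C@@H](c1cc(OC)c(O[Si](C(C)C)(C(C)C)C(C)C)c(OC)c1)[C@@H](CO[Si](C)(C)C(C)(C)C)[C@@H](C(O)c1cc(OC)c(OCc2ccccc2)c(OC)c1)CO[Si](C)(C)C(C)(C)C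
F4 | step 7 | (1R,2R,3R)-2,3-bis[(tert-butyldimethylsilyloxy)methyl]-4-(4-hydroxy-3,5-dimethoxyphenyl)-1-[3,5-dimethoxy-4-(triisopropylsilyloxy)phenyl]butane-1,4-diol, mixture of C-4 epimers | O[C@@H](c1cc(OC)c(O[Si](C(C)C)(C(C)C)C(C)C)c(OC)c1)[C@@H](CO[Si](C)(C)C(C)(C)C)[C@@H](C(O)c1cc(OC)c(O)c(OC)c1)CO[Si](C)(C)C(C)(C)C
F5 | step 3 | (3S,4R,5R)-4-{2-[4-(benzyloxy)-3,5-dimethoxyphenyl]-1,3-dithian-2-yl}-3-[3,5-dimethoxy-4-(triisopropylsilyloxy)benzoyl]-5-[(1R,2S,5R)-menthyloxy]dihydrofuran-2(3H)-one | O=C1O[C@@H](O[C@@H]2C[C@H](C)CC[C@H]2C(C)C)[C@H](C2(c3cc(OC)c(OCc4ccccc4)c(OC)c3)SCCCS2)[C@H]1C(=O)c1cc(OC)c(O[Si](C(C)C)(C(C)C)C(C)C)c(OC)c1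
F6 | step 6 | (1R,2R,3R)-4-[4-(benzyloxy)-3,5-dimethoxyphenyl]-2,3-bis[(tert-butyldimethylsilyloxy)methyl]-1-[3,5-dimethoxy-4-(triisopropylsilyloxy)phenyl]butan-1-ol | O[C@@H](c1cc(OC)c(O[Si](C(C)C)(C(C)C)C(C)C)c(OC)c1)[C@@H](CO[Si](C)(C)C(C)(C)C)[C@@H](Cc1cc(OC)c(OCc2ccccc2)c(OC)c1)CO[Si](C)(C)C(C)(C)C
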